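The route rests on closing ring B (the cyclohexane) at the bond between C9, the quaternary carbon shared with ring A (the cyclopentane) that carries the acetoxymethyl carbon C17, and the neighbouring methylene C8. C9 is treated as the α-carbon of a C17 ester: the lithium dienolate of a cyclopent-1-enecarboxylate, already tied through C4 to C5 of an enantioenriched ring C (the cycloheptene), is alkylated by a bromoethyl arm on C6. One operation closes ring B, sets the C9 stereocentre from the trans C5/C6 array, and moves the ring A double bond to C3=C4, where a later radical lactone annulation fixes C3 and the trans A/B fusion.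

Key step: step 11

Remark (numbering and transient centres): ring A = C1–C2–C3–C4–C9 (C2 bears the lactone oxygen, C3 the lactone carbon), ring B = C4–C5–C6–C7–C8–C9, ring C = C5–C6–C14–C13–C12–C11–C10; C15 = methyl on C12, C16 = methyl on C6, C17 = oxygenated carbon on C9; β is the face of C17 and H5, α the face of C16; the carbinol carbon of 10 and 11 and the acetal carbon of 18–20 are carried as epimer mixtures and written without configuration, because both centres are destroyed later.

Step 1
Reactants: 1 1,4-dioxaspiro[4.4]nonan-7-one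
Product: 2 methyl 8-oxo-1,4-dioxaspiro[4.4]nonane-7-carboxylate
Conditions: NaH, dimethyl carbonate, THF, reflux; then 1 M HCl
Reagents that add atoms: dimethyl carbonate COC(=O)OC
Why: Crossed Claisen C-acylation of the ketone sodium enolate by dimethyl carbonate should occur at the methylene remote from the ketal, which is less hindered and gives the β-keto ester enolate that cannot lose a ketal oxygen.

Step 2
Reactants: 2 methyl 8-oxo-1,4-dioxaspiro[4.4]nonane-7-carboxylate
Product: 3 methyl 8-(trifluoromethanesulfonyloxy)-1,4-dioxaspiro[4.4]non-7-ene-7-carboxylate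
Conditions: NaH, THF, 0 °C; then Tf2O, −78 to 0 °C
Reagents that add atoms: trifluoromethanesulfonic anhydride O=S(=O)(OS(=O)(=O)C(F)(F)F)C(F)(F)F
Why: O-Sulfonylation of the sodium enolate of the β-keto ester should give the tetrasubstituted enol triflate, the ester fixing the double bond between the future C9 and C4.

Step 3
Reactants: 3 methyl 8-(trifluoromethanesulfonyloxy)-1,4-dioxaspiro[4.4]non-7-ene-7-carboxylate
Product: 4 methyl 8-(4,4,5,5-tetramethyl-1,3,2-dioxaborolan-2-yl)-1,4-dioxaspiro[4.4]non-7-ene-7-carboxylate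
Conditions: B2pin2, PdCl2(PPh3)2 (cat.), PPh3, KOPh, toluene, 50 °C
Reagents that add atoms: bis(pinacolato)diboron CC1(C)OB(OC1(C)C)B1OC(C)(C)C(C)(C)O1
Why: Miyaura borylation (oxidative addition of the enol triflate to zerovalent palladium, phenoxide-assisted transmetalation from B2pin2, reductive elimination) should give the β-boryl enoate, a reaction type established for triflates of cyclic β-keto esters.

Step 4
Reactants: 5 3-methylcyclohept-2-en-1-one
Product: 6 3-methylcyclohepta-2,6-dien-1-one
Conditions: LiN(iPr)2, THF, −78 °C; then N-tert-butylbenzenesulfinimidoyl chloride, −78 °C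
Reagents that add atoms: none
Why: Kinetic α'-lithiation, attack of the enolate on sulfur and syn-elimination of the sulfenamide (one-pot enolate dehydrogenation) should introduce the C5=C6 double bond and give the cross-conjugated dienone.

Step 5
Reactants: 6 3-methylcyclohepta-2,6-dien-1-one; 4 methyl 8-(4,4,5,5-tetramethyl-1,3,2-dioxaborolan-2-yl)-1,4-dioxaspiro[4.4]non-7-ene-7-carboxylate
Product: 7 methyl 8-[(1S)-5-methyl-3-oxocyclohept-4-en-1-yl]-1,4-dioxaspiro[4.4]non-7-ene-7-carboxylate
Conditions: [RhCl(C2H4)2]2 (cat.), (S)-BINAP, K3PO4, dioxane–H2O 10:1, 60 °C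
Reagents that add atoms: none
Why: Hayashi–Miyaura rhodium-catalysed asymmetric 1,4-addition should transfer the alkenyl group only to the β-unsubstituted enone terminus C5 (the C12 terminus carries a methyl group), and (S)-BINAP should set C5 as S by the facial sense established for cyclohept-2-enone.

Step 6
Reactants: 7 methyl 8-[(1S)-5-methyl-3-oxocyclohept-4-en-1-yl]-1,4-dioxaspiro[4.4]non-7-ene-7-carboxylate
Product: 8 methyl 8-[(1S,2R)-2,5-dimethyl-3-oxocyclohept-4-en-1-yl]-1,4-dioxaspiro[4.4]non-7-ene-7-carboxylate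
Conditions: LiN(iPr)2, THF, −78 °C; then MeI, −78 to −20 °C
Reagents that add atoms: iodomethane CI
Why: Kinetic deprotonation at the only α-methylene (C6) gives the cross-conjugated lithium enolate, whose methylation should occur mainly trans to the C5 substituent; the C6 configuration is erased in step 7, so the isomer ratio is immaterial.

Step 7
Reactants: 8 methyl 8-[(1S,2R)-2,5-dimethyl-3-oxocyclohept-4-en-1-yl]-1,4-dioxaspiro[4.4]non-7-ene-7-carboxylate
Product: 9 methyl 8-[(1R,2R)-2-(2-bromoethyl)-2,5-dimethyl-3-oxocyclohept-4-en-1-yl]-1,4-dioxaspiro[4.4]non-7-ene-7-carboxylate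
Conditions: LiN(iPr)2, THF, −78 °C; then DMPU, 2-bromoethyl trifluoromethanesulfonate, −78 to −30 °C
Reagents that add atoms: 2-bromoethyl trifluoromethanesulfonate O=S(=O)(OCCBr)C(F)(F)F
Why: Re-enolisation at C6 gives a planar tetrasubstituted enolate whose C-alkylation by the primary triflate should occur anti to the bulky C5 substituent, placing the C7–C8 arm trans and the methyl C16 cis to C4 as the trans B/C fusion requires; triflate leaves far faster than bromide, so the bromide is kept.

Step 8
Reactants: 9 methyl 8-[(1R,2R)-2-(2-bromoethyl)-2,5-dimethyl-3-oxocyclohept-4-en-1-yl]-1,4-dioxaspiro[4.4]non-7-ene-7-carboxylate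
Product: 10 methyl 8-[2-(2-bromoethyl)-3-hydroxy-2,5-dimethylcyclohept-4-en-1-yl]-1,4-dioxaspiro[4.4]non-7-ene-7-carboxylate (C5 and C6 as in 9)
Conditions: NaBH4, CeCl3·7H2O, MeOH, 0 °C
Reagents that add atoms: none
Why: Luche reduction should give clean 1,2-reduction of the enone without touching the conjugated ester, the ketal or the bromide; the new carbinol centre is removed in step 10.

Step 9
Reactants: 10 methyl 8-[2-(2-bromoethyl)-3-hydroxy-2,5-dimethylcyclohept-4-en-1-yl]-1,4-dioxaspiro[4.4]non-7-ene-7-carboxylate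
Product: 11 methyl 8-[3-acetoxy-2-(2-bromoethyl)-2,5-dimethylcyclohept-4-en-1-yl]-1,4-dioxaspiro[4.4]non-7-ene-7-carboxylate
Conditions: Ac2O, Et3N, DMAP (cat.), CH2Cl2, 23 °C
Reagents that add atoms: acetic anhydride CC(=O)OC(C)=O
Why: DMAP-catalysed acetylation turns the hindered allylic alcohol into a leaving group for π-allyl formation.

Step 10
Reactants: 11 methyl 8-[3-acetoxy-2-(2-bromoethyl)-2,5-dimethylcyclohept-4-en-1-yl]-1,4-dioxaspiro[4.4]non-7-ene-7-carboxylate
Product: 12 methyl 8-[(1S,2R)-2-(2-bromoethyl)-2,5-dimethylcyclohept-4-en-1-yl]-1,4-dioxaspiro[4.4]non-7-ene-7-carboxylate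
Conditions: Pd(PPh3)4 (cat.), NaBH4, DME, 0 to 23 °C
Reagents that add atoms: none
Why: Tsuji–Trost-type ionisation by zerovalent palladium to the π-allyl complex and hydride transfer from borohydride to the less substituted allyl terminus C14 should remove the oxygen and leave the trisubstituted C12=C13 double bond in place.

Step 11
Reactants: 12 methyl 8-[(1S,2R)-2-(2-bromoethyl)-2,5-dimethylcyclohept-4-en-1-yl]-1,4-dioxaspiro[4.4]non-7-ene-7-carboxylate
Product: 13 tricyclic ketal ester (ring A: ethylene ketal at C2, C3=C4; C9: β-CO2Me as C17; ring C: C12=C13; 5β-H, 6α-methyl)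
Conditions: LiN(iPr)2 (1.3 equiv), THF–DMPU, −78 °C, then −78 to −20 °C
Reagents that add atoms: none
Why: LiN(iPr)2 removes a γ-proton at C3 of the cyclopentenyl ester to give the lithium dienolate (C17(OLi)(OMe)=C9–C4=C3), whose α-carbon C9 displaces bromide at C8 in an intramolecular SN2 reaction. The closest known reaction type is the deconjugative α-alkylation of ester dienolates, here in its intramolecular form. Ring B closes in a 6-(enolexo)-exo-tet mode, and because C4 stays sp2 no ring-fusion stereocentre at C4 has to be set in this step. The C9 stereocentre is controlled by C5 and C6: the ring C bonds C5–C10 and C6–C14 are trans and can only be diequatorial on the forming chair, which fixes the face from which C8 reaches C9 and leaves the ester carbon C17 axial, anti to the C6 methyl and syn to H5. The step needs α- over γ-alkylation and ring closure over loss of a ketal oxygen by β-elimination; ester dienolates react at the α-carbon, closure at C3 would force C10 against the enolate group on C9 (allylic strain), and the dienolate is kept cold with DMPU so that the 6-ring closure outruns elimination.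

Step 12
Reactants: 13 tricyclic ketal ester
Product: 15 hydroxy enone (C2 ketone conjugated with C3=C4; 9β-CH2OH; C12=C13; 5β-H, 6α-methyl), via ketal alcohol 14 (not isolated)
Conditions: LiAlH4, THF, 0 °C; then 1 M HCl, THF, 23 °C
Reagents that add atoms: water O
Why: LiAlH4 reduces the neopentyl ester to the primary alcohol at C17, and the acidic work-up hydrolyses the ketal, the liberated C2 ketone being conjugated at once with the C3=C4 double bond.

Step 13
Reactants: 15 hydroxy enone
Product: 16 acetoxy enone (as 15 with 9β-CH2OAc)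
Conditions: Ac2O, pyridine, DMAP (cat.), CH2Cl2, 23 °C
Reagents that add atoms: acetic anhydride CC(=O)OC(C)=O
Why: The only hydroxyl group is acetylated under DMAP catalysis, which installs the acetate of the target.

Step 14
Reactants: 16 acetoxy enone
Product: 17 allylic alcohol (2β-OH, C3=C4, 9β-CH2OAc, C12=C13)
Conditions: NaBH4, CeCl3·7H2O, MeOH, −40 °C
Reagents that add atoms: none
Why: Luche 1,2-reduction of the cyclopentenone should deliver hydride to the α face, opposite the angular acetoxymethyl group on C9, giving the 2β alcohol cis to C17, the outcome known for hydrindenones with an angular substituent.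

Step 15
Reactants: 17 allylic alcohol
Product: 18 mixed acetal (2β-O–CH(OMe)–C(Br)=CH2)
Conditions: methoxyallene, NBS, CH2Cl2, −40 °C
Reagents that add atoms: methoxyallene COC=C=C; N-bromosuccinimide O=C1CCC(=O)N1Br
Why: Bromoalkoxylation of the allenyl ether (bromine transfer to the central allene carbon, capture of the oxocarbenium ion by the alcohol) gives the 2-bromoallyl mixed acetal, the enol ether being far more nucleophilic than the two trisubstituted alkenes.

Step 16
Reactants: 18 mixed acetal
Product: 19 lactol methyl ether (cis-fused 2-methoxy-3-methyleneoxolane on the β face of C2–C3; 3α-H, 4α-H, trans A/B fusion)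
Conditions: Bu3SnH, AIBN (cat.), benzene, 80 °C, slow addition
Reagents that add atoms: none
Why: Ueno–Stork-type radical cyclization, in which the vinyl radical closes 5-exo onto C3 on the β face dictated by the C2–O tether and the tertiary C4 radical takes hydrogen from Bu3SnH on the α face, opposite the angular C17 group and the new ring, which sets the trans A/B fusion.

Step 17
Reactants: 19 lactol methyl ether
Product: 21 α-methylene lactone with C12=C13 alkene (the target lacking the epoxide oxygen), via lactol 20 (not isolated)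
Conditions: CrO3, H2SO4, acetone–H2O, 0 °C
Reagents that add atoms: water O
Why: Jones oxidation hydrolyses the allylic methyl acetal to the lactol and oxidises it to the α-methylene-γ-butyrolactone, a sequence known for 2-alkoxy-3-methyleneoxolanes, while acetate and trisubstituted alkene should tolerate the brief acidic conditions.

Step 18
Reactants: 21 α-methylene lactone with C12=C13 alkene
Product: 22 CNP0149939.1 (12β,13β-epoxide)
Conditions: mCPBA, NaHCO3, CH2Cl2, 0 °C
Reagents that add atoms: 3-chloroperbenzoic acid O=C(OO)c1cccc(Cl)c1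
Why: Prilezhaev epoxidation should take place only at the electron-rich trisubstituted C12=C13 alkene (the α-methylene lactone is electron-poor) and from the β face, anti to the axial C16 methyl on C6 that shields the α face, as in the epoxidation of steroidal 2-enes anti to the angular methyl group.

Compound list
1 | 1,4-dioxaspiro[4.4]nonan-7-one | O=C1CCC2(C1)OCCO2 | starting material
2 | methyl 8-oxo-1,4-dioxaspiro[4.4]nonane-7-carboxylate (racemic, enolisable) | COC(=O)C1CC2(CC1=O)OCCO2 | intermediate
3 | methyl 8-(trifluoromethanesulfonyloxy)-1,4-dioxaspiro[4.4]non-7-ene-7-carboxylate | COC(=O)C1=C(OS(=O)(=O)C(F)(F)F)CC2(C1)OCCO2 | intermediate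
4 | methyl 8-(4,4,5,5-tetramethyl-1,3,2-dioxaborolan-2-yl)-1,4-dioxaspiro[4.4]non-7-ene-7-carboxylate | COC(=O)C1=C(B2OC(C)(C)C(C)(C)O2)CC3(C1)OCCO3 | intermediate
5 | 3-methylcyclohept-2-en-1-one | CC1=CC(=O)CCCC1 | starting material
6 | 3-methylcyclohepta-2,6-dien-1-one | CC1=CC(=O)C=CCC1 | intermediate
7 | methyl 8-[(1S)-5-methyl-3-oxocyclohept-4-en-1-yl]-1,4-dioxaspiro[4.4]non-7-ene-7-carboxylate | CC1=CC(=O)C[C@H](CC1)C2=C(C(=O)OC)CC3(C2)OCCO3 | intermediate
8 | methyl 8-[(1S,2R)-2,5-dimethyl-3-oxocyclohept-4-en-1-yl]-1,4-dioxaspiro[4.4]non-7-ene-7-carboxylate (2-methyl trans to the spirocyclic group) | CC1=CC(=O)[C@H](C)[C@H](CC1)C2=C(C(=O)OC)CC3(C2)OCCO3 | intermediate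
9 | methyl 8-[(1R,2R)-2-(2-bromoethyl)-2,5-dimethyl-3-oxocyclohept-4-en-1-yl]-1,4-dioxaspiro[4.4]non-7-ene-7-carboxylate (bromoethyl trans, methyl cis to the spirocyclic group) | CC1=CC(=O)[C@](C)(CCBr)[C@H](CC1)C2=C(C(=O)OC)CC3(C2)OCCO3 | intermediate
10 | methyl 8-[2-(2-bromoethyl)-3-hydroxy-2,5-dimethylcyclohept-4-en-1-yl]-1,4-dioxaspiro[4.4]non-7-ene-7-carboxylate (C5, C6 as in 9; carbinol carbon epimeric) | CC1=CC(O)[C@](C)(CCBr)[C@H](CC1)C2=C(C(=O)OC)CC3(C2)OCCO3 | intermediate
11 | methyl 8-[3-acetoxy-2-(2-bromoethyl)-2,5-dimethylcyclohept-4-en-1-yl]-1,4-dioxaspiro[4.4]non-7-ene-7-carboxylate (C5, C6 as in 9; acetoxy carbon epimeric) | CC1=CC(OC(C)=O)[C@](C)(CCBr)[C@H](CC1)C2=C(C(=O)OC)CC3(C2)OCCO3 | intermediate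
12 | methyl 8-[(1S,2R)-2-(2-bromoethyl)-2,5-dimethylcyclohept-4-en-1-yl]-1,4-dioxaspiro[4.4]non-7-ene-7-carboxylate | CC1=CC[C@](C)(CCBr)[C@H](CC1)C2=C(C(=O)OC)CC3(C2)OCCO3 | intermediate
13 | tricyclic ketal ester (C2 ethylene ketal, C3=C4, 9β-CO2Me, C12=C13, 5β-H, 6α-methyl) | O1CCOC12C[C@]3(C(=O)OC)CC[C@@]4(C)CC=C(C)CC[C@@H]4C3=C2 | intermediate
14 | ketal alcohol (as 13 with 9β-CH2OH) | O1CCOC12C[C@]3(CO)CC[C@@]4(C)CC=C(C)CC[C@@H]4C3=C2 | intermediate
15 | hydroxy enone (C2 ketone, C3=C4, 9β-CH2OH, C12=C13, 5β-H, 6α-methyl) | O=C1C[C@]2(CO)CC[C@@]3(C)CC=C(C)CC[C@@H]3C2=C1 | intermediate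
16 | acetoxy enone (as 15 with 9β-CH2OAc) | O=C1C[C@]2(COC(C)=O)CC[C@@]3(C)CC=C(C)CC[C@@H]3C2=C1 | intermediate
17 | allylic alcohol (2β-OH, C3=C4, 9β-CH2OAc, C12=C13) | O[C@H]1C[C@]2(COC(C)=O)CC[C@@]3(C)CC=C(C)CC[C@@H]3C2=C1 | intermediate
18 | mixed acetal (2β-O–CH(OMe)–C(Br)=CH2; acetal carbon epimeric) | C=C(Br)C(OC)O[C@H]1C[C@]2(COC(C)=O)CC[C@@]3(C)CC=C(C)CC[C@@H]3C2=C1 | intermediate
19 | lactol methyl ether (β-face cis-fused 2-methoxy-3-methyleneoxolane on C2–C3; 3α-H, 4α-H; acetal carbon epimeric) | C=C1C(OC)O[C@H]2C[C@]3(COC(C)=O)CC[C@@]4(C)CC=C(C)CC[C@@H]4[C@H]3[C@@H]12 | intermediate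
20 | lactol (as 19 with OH in place of OMe) | C=C1C(O)O[C@H]2C[C@]3(COC(C)=O)CC[C@@]4(C)CC=C(C)CC[C@@H]4[C@H]3[C@@H]12 | intermediate
21 | α-methylene lactone with C12=C13 alkene (target lacking the epoxide oxygen) | C=C1C(=O)O[C@H]2C[C@]3(COC(C)=O)CC[C@@]4(C)CC=C(C)CC[C@@H]4[C@H]3[C@@H]12 | intermediate
22 | CNP0149939.1 (12β,13β-epoxide of 21) | C=C1C(=O)O[C@H]2C[C@]3(COC(C)=O)CC[C@@]4(C)C[C@H]5O[C@@]5(C)CC[C@@H]4[C@H]3[C@@H]12 | target

Total step count: 18. Longest linear sequence: 17 steps (from 1 through steps 1–3 and 5–18).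

Steps most likely to fail

Step 11 (key step). The dienolate may expel a ketal oxygen by β-elimination, opening the dioxolane, or close at the γ-carbon C3 faster than it alkylates at C9. The fallback sets out from 12. iBu2AlH (CH2Cl2, −78 °C) reduces the ester to the allylic alcohol {8-[(1S,2R)-2-(2-bromoethyl)-2,5-dimethylcyclohept-4-en-1-yl]-1,4-dioxaspiro[4.4]non-7-en-7-yl}methanol F1, and MnO2 (CH2Cl2, 23 °C) gives the enal 8-[(1S,2R)-2-(2-bromoethyl)-2,5-dimethylcyclohept-4-en-1-yl]-1,4-dioxaspiro[4.4]non-7-ene-7-carbaldehyde F2. KOtBu in tBuOH–THF at 0 °C forms the more delocalised potassium dienolate of the aldehyde reversibly; its intramolecular C-alkylation at C9 (the classical deconjugative alkylation of an enal) should give the tricyclic ketal aldehyde F3 (13 with CHO in place of CO2Me). NaBH4 in MeOH then gives 14, and 1 M HCl brings the sequence back to the route at 15.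

Step 5. Transmetalation of the hindered, electron-poor alkenylboronate to rhodium may be slower than its protodeboronation. The fallback sets out from 2. PPh3·I2 and Et3N in MeCN should give the vinyl iodide methyl 8-iodo-1,4-dioxaspiro[4.4]non-7-ene-7-carboxylate F4. Iodine–magnesium exchange with iPrMgCl·LiCl (THF, −40 °C) gives the ester-stabilised alkenylmagnesium reagent chloro[7-(methoxycarbonyl)-1,4-dioxaspiro[4.4]non-7-en-8-yl]magnesium F5. This is added to dienone 6 under copper catalysis (CuBr·SMe2, a chiral ferrocenyl diphosphine of the Josiphos type in the enantiomeric form that gives S at C5, tBuOMe, −75 °C), an asymmetric conjugate addition of a Grignard reagent, and the sequence comes back to the route at 7.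

Step 16. The vinyl radical may be reduced by the stannane or undergo a 1,5-hydrogen shift before it closes onto the hindered C3. The fallback sets out from 17. Propiolic acid, DCC and DMAP (cat.) in CH2Cl2 at −20 °C give the prop-2-ynoate ester of 17 F6. Bu3SnH and AIBN in benzene at 80 °C (stannyl-radical addition to the alkyne terminus, 5-exo closure of the α-carbonyl vinyl radical onto C3, hydrogen transfer to C4 from the α face) should give the α-(tributylstannylmethylidene) lactone F7. Protodestannylation with HCl in wet CH2Cl2 comes back to the route at 21, so that 18–20 are bypassed.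

Further compounds
F1 | step 11 | {8-[(1S,2R)-2-(2-bromoethyl)-2,5-dimethylcyclohept-4-en-1-yl]-1,4-dioxaspiro[4.4]non-7-en-7-yl}methanol | CC1=CC[C@](C)(CCBr)[C@H](CC1)C2=C(CO)CC3(C2)OCCO3
F2 | step 11 | 8-[(1S,2R)-2-(2-bromoethyl)-2,5-dimethylcyclohept-4-en-1-yl]-1,4-dioxaspiro[4.4]non-7-ene-7-carbaldehyde | CC1=CC[C@](C)(CCBr)[C@H](CC1)C2=C(C=O)CC3(C2)OCCO3
F3 | step 11 | tricyclic ketal aldehyde (13 with 9β-CHO in place of CO2Me) | O1CCOC12C[C@]3(C=O)CC[C@@]4(C)CC=C(C)CC[C@@H]4C3=C2
F4 | step 5 | methyl 8-iodo-1,4-dioxaspiro[4.4]non-7-ene-7-carboxylate | COC(=O)C1=C(I)CC2(C1)OCCO2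
F5 | step 5 | chloro[7-(methoxycarbonyl)-1,4-dioxaspiro[4.4]non-7-en-8-yl]magnesium | COC(=O)C1=C([Mg]Cl)CC2(C1)OCCO2
F6 | step 16 | prop-2-ynoate ester of 17 (2β-O–CO–C≡CH) | C#CC(=O)O[C@H]1C[C@]2(COC(C)=O)CC[C@@]3(C)CC=C(C)CC[C@@H]3C2=C1
F7 | step 16 | α-(tributylstannylmethylidene) lactone (21 with CH–SnBu3 in place of the methylene CH2) | CCCC[Sn](CCCC)(CCCC)C=C1C(=O)O[C@H]2C[C@]3(COC(C)=O)CC[C@@]4(C)CC=C(C)CC[C@@H]4[C@H]3[C@@H]12
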